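**Retrosynthetic overview**

1. Numbering used: tetrahydrofuro[3,4-c]furan-1-one with C1(=O), O2, C3 (trihydroxyphenyl), C3a, C4 (CH2), O5, C6 (dihydroxyphenyl), C6a. The target is (3S,3aR,6S,6aS): cis-fused, both aryl groups on the convex face.
2. Last disconnections: the five O-benzyl groups, then the C6–aryl bond (convex-face Friedel–Crafts arylation of a bicyclic lactol by 1,2-bis(benzyloxy)benzene).
3. Key disconnection: the C1(=O)–O2 unit leaves as CO2, cutting O2–C3 and C1–C6a in one operation; C3 and C6a then close to a cyclopropane (C3–C3a–C6a) fused to the oxolane lactol.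
4. Enabling feature: in the γ-lactone ring the benzylic, O-bearing C3 (trioxygenated aryl ring as donor) and C6a (alpha to the formyl-level acetal carbon C6 of the oxolane ring, the acceptor) are 1,3-related through C3a. The C3–C6a bond of the cyclopropane is therefore polarised to take up CO2 (C6a to carbon, carboxylate oxygen to C3).
5. The cyclopropane lactol comes from the lactone made by catalytic enantioselective intramolecular cyclopropanation of an (E)-cinnamyl diazoacetate. Ring order: cyclopropane plus oxolane ring (as lactone, then lactol); γ-lactone ring by CO2 insertion; second aryl ring last.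

Key step: step 7

Assumption: the 4R enantiomer of the dirhodium carboxamidate catalyst is taken to give the (1S,5R,6R) lactone, the sense shown by the R series of these catalysts with allylic diazoacetates; the 4S catalyst would be used if the opposite sense were found.

**Route**

Step 1
Reactants: 1 3,4,5-tris(benzyloxy)benzaldehyde; 2 triethyl phosphonoacetate
Product: 3 ethyl (2E)-3-[3,4,5-tris(benzyloxy)phenyl]prop-2-enoate
Conditions: NaH, THF, 0 °C to rt
Reagents that add atoms: none
Why: Horner–Wadsworth–Emmons olefination of an aromatic aldehyde with a stabilised phosphonate should give the (E)-cinnamate.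

Step 2
Reactants: 3 ethyl (2E)-3-[3,4,5-tris(benzyloxy)phenyl]prop-2-enoate
Product: 4 (2E)-3-[3,4,5-tris(benzyloxy)phenyl]prop-2-en-1-ol
Conditions: iBu2AlH (2.5 equiv), CH2Cl2, −78 °C; aq. KNaC4H4O6 work-up
Reagents that add atoms: none
Why: 1,2-reduction of a conjugated ester by the aluminium hydride should give the allylic alcohol without touching the alkene or the benzyl ethers.

Step 3
Reactants: 4 (2E)-3-[3,4,5-tris(benzyloxy)phenyl]prop-2-en-1-ol; 5 bromoacetyl bromide
Product: 6 (2E)-3-[3,4,5-tris(benzyloxy)phenyl]prop-2-en-1-yl bromoacetate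
Conditions: NaHCO3, MeCN, 0 °C
Reagents that add atoms: none
Why: O-acylation of a primary allylic alcohol by an acid bromide under bicarbonate buffering should avoid ionisation of the electron-rich cinnamyl system.

Step 4
Reactants: 6 (2E)-3-[3,4,5-tris(benzyloxy)phenyl]prop-2-en-1-yl bromoacetate
Product: 7 (2E)-3-[3,4,5-tris(benzyloxy)phenyl]prop-2-en-1-yl diazoacetate
Conditions: N,N′-ditosylhydrazine, DBU, THF, 0 °C
Reagents that add atoms: N,N′-ditosylhydrazine, Cc1ccc(cc1)S(=O)(=O)NNS(=O)(=O)c1ccc(C)cc1
Why: N-alkylation of the bis-sulfonyl hydrazine by the bromoacetate followed by base-induced loss of two sulfinate ions (Bamford–Stevens-type elimination) should give the diazoacetate.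

Step 5
Reactants: 7 (2E)-3-[3,4,5-tris(benzyloxy)phenyl]prop-2-en-1-yl diazoacetate
Product: 8 (1S,5R,6R)-6-[3,4,5-tris(benzyloxy)phenyl]-3-oxabicyclo[3.1.0]hexan-2-one
Conditions: Rh2(4R-MPPIM)4 (dirhodium tetrakis[methyl (4R)-2-oxo-1-(3-phenylpropanoyl)imidazolidine-4-carboxylate], 1 mol %), CH2Cl2, 40 °C, slow addition of 7
Reagents that add atoms: none
Why: Intramolecular cyclopropanation of an allylic diazoacetate through a chiral dirhodium carboxamidate carbene should place the aryl group exo (trans to the lactone ring) from the (E)-alkene geometry, while the catalyst selects the alkene face and so sets C1, C5 and C6 together.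

Step 6
Reactants: 8 (1S,5R,6R)-6-[3,4,5-tris(benzyloxy)phenyl]-3-oxabicyclo[3.1.0]hexan-2-one
Product: 9 (1S,5R,6R)-6-[3,4,5-tris(benzyloxy)phenyl]-3-oxabicyclo[3.1.0]hexan-2-ol
Conditions: iBu2AlH (1.1 equiv), CH2Cl2, −78 °C; aq. KNaC4H4O6 work-up
Reagents that add atoms: none
Why: Low-temperature partial reduction of a γ-lactone should stop at the aluminium hemiacetal and give the lactol, leaving the three stereocentres untouched.

Step 7
Reactants: 9 (1S,5R,6R)-6-[3,4,5-tris(benzyloxy)phenyl]-3-oxabicyclo[3.1.0]hexan-2-ol; 10 carbon dioxide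
Product: 14 (3S,3aR,6aS)-6-hydroxy-3-[3,4,5-tris(benzyloxy)phenyl]tetrahydro-1H,3H-furo[3,4-c]furan-1-one, via iodo enolate 11 (not isolated), via iodo carboxylate 12 (not isolated), via formyl lactone 13 (not isolated)
Conditions: MgI2 (1.5 equiv), iPr2NEt (1.0 equiv), CO2 (5 bar), THF, 60 °C; then aq. citric acid
Reagents that add atoms: none
Why: Proposed new method: MgI2 binds the ring-opened hydroxy aldehyde form of 9, iodide opens the polarised C1–C6 bond of this donor–acceptor cyclopropane at the benzylic carbon to give magnesium enolate 11, the enolate carbon adds to CO2 to give the chelated formyl carboxylate 12, the carboxylate oxygen displaces the benzylic iodide to give formyl lactone 13, and the hydroxymethyl group adds to the formyl group to give 14. The closest known reaction types are the Lewis-acid-mediated formal [3+2] cycloadditions of donor–acceptor cyclopropanes with aldehydes and heterocumulenes, the MgI2-mediated ring expansion of acceptor cyclopropanes with imines, and the magnesium-mediated carboxylation of enolisable carbonyl compounds with CO2; CO2 has not been used as the two-atom partner. The γ-lactone ring closes by 5-exo-tet O-alkylation and the oxolane ring re-closes by 5-exo-trig hemiacetal formation. C3 is set by double inversion (iodide, then carboxylate), that is net retention of the cyclopropane configuration, and iodide exchange can only lead to the same, more stable trans (exo-aryl) lactone; C3a is untouched; C6a, epimerisable in 13, is fixed by the lactol ring because only the cis-fused bicycle can close; C6 is an anomeric mixture that is erased in step 8. The step needs cleavage of the cyclopropane bond that joins the donor and the acceptor carbon, which the tris(benzyloxy)phenyl group on one carbon and the formyl group on the other secure, and C-carboxylation of the enolate in preference to O-alkylation or loss of HI, which CO2 pressure and chelation of the magnesium formylacetate should favour.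

Step 8
Reactants: 14 (3S,3aR,6aS)-6-hydroxy-3-[3,4,5-tris(benzyloxy)phenyl]tetrahydro-1H,3H-furo[3,4-c]furan-1-one; 15 1,2-bis(benzyloxy)benzene
Product: 16 (3S,3aR,6S,6aS)-6-[3,4-bis(benzyloxy)phenyl]-3-[3,4,5-tris(benzyloxy)phenyl]tetrahydro-1H,3H-furo[3,4-c]furan-1-one
Conditions: 15 (5 equiv), Sc(OTf)3 (10 mol %), 4 Å molecular sieves, CH2Cl2, −20 to 0 °C
Reagents that add atoms: none
Why: Lewis-acid-catalysed dehydrative Friedel–Crafts C-arylation of a cyclic hemiacetal through its oxocarbenium ion (C-aryl glycoside type) should occur para to a benzyloxy group and from the convex face of the cis-fused bicycle, which sets C6 with the aryl group exo (6S) while C6a can only remain cis-fused.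

Step 9
Reactants: 16 (3S,3aR,6S,6aS)-6-[3,4-bis(benzyloxy)phenyl]-3-[3,4,5-tris(benzyloxy)phenyl]tetrahydro-1H,3H-furo[3,4-c]furan-1-one
Product: 17 (3S,3aR,6S,6aS)-6-(3,4-dihydroxyphenyl)-3-(3,4,5-trihydroxyphenyl)tetrahydro-1H,3H-furo[3,4-c]furan-1-one
Conditions: H2 (1 atm), Pd/C (10 %), EtOAc–MeOH, rt, stopped at full debenzylation
Reagents that add atoms: none
Why: Hydrogenolysis of the five aryl benzyl ethers over palladium on carbon under neutral conditions should be faster than cleavage of the benzylic C3–O2 and C6–O5 bonds and does not touch any stereocentre.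

**Compound list**

1 | 3,4,5-tris(benzyloxy)benzaldehyde | O=Cc1cc(OCc2ccccc2)c(OCc2ccccc2)c(OCc2ccccc2)c1 | starting material
2 | triethyl phosphonoacetate | CCOC(=O)CP(=O)(OCC)OCC | starting material
3 | ethyl (2E)-3-[3,4,5-tris(benzyloxy)phenyl]prop-2-enoate | CCOC(=O)/C=C/c1cc(OCc2ccccc2)c(OCc2ccccc2)c(OCc2ccccc2)c1 | intermediate
4 | (2E)-3-[3,4,5-tris(benzyloxy)phenyl]prop-2-en-1-ol | OC/C=C/c1cc(OCc2ccccc2)c(OCc2ccccc2)c(OCc2ccccc2)c1 | intermediate
5 | bromoacetyl bromide | BrCC(Br)=O | starting material
6 | (2E)-3-[3,4,5-tris(benzyloxy)phenyl]prop-2-en-1-yl bromoacetate | BrCC(=O)OC/C=C/c1cc(OCc2ccccc2)c(OCc2ccccc2)c(OCc2ccccc2)c1 | intermediate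
7 | (2E)-3-[3,4,5-tris(benzyloxy)phenyl]prop-2-en-1-yl diazoacetate | [N-]=[N+]=CC(=O)OC/C=C/c1cc(OCc2ccccc2)c(OCc2ccccc2)c(OCc2ccccc2)c1 | intermediate
8 | (1S,5R,6R)-6-[3,4,5-tris(benzyloxy)phenyl]-3-oxabicyclo[3.1.0]hexan-2-one | O=C1OC[C@@H]2[C@@H](c3cc(OCc4ccccc4)c(OCc4ccccc4)c(OCc4ccccc4)c3)[C@H]12 | intermediate
9 | (1S,5R,6R)-6-[3,4,5-tris(benzyloxy)phenyl]-3-oxabicyclo[3.1.0]hexan-2-ol (both C2 epimers; ring-chain tautomer of the cis hydroxy aldehyde) | OC1OC[C@@H]2[C@@H](c3cc(OCc4ccccc4)c(OCc4ccccc4)c(OCc4ccccc4)c3)[C@H]12 | intermediate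
10 | carbon dioxide | O=C=O | starting material
11 | iodomagnesium enolate of (3R,4R)-3-(hydroxymethyl)-4-iodo-4-[3,4,5-tris(benzyloxy)phenyl]butanal, drawn as the parent aldehyde | O=CC[C@H](CO)[C@@H](I)c1cc(OCc2ccccc2)c(OCc2ccccc2)c(OCc2ccccc2)c1 | intermediate
12 | magnesium salt of (3R,4R)-2-formyl-3-(hydroxymethyl)-4-iodo-4-[3,4,5-tris(benzyloxy)phenyl]butanoic acid (C2 not defined), drawn as the acid | OC(=O)C(C=O)[C@H](CO)[C@@H](I)c1cc(OCc2ccccc2)c(OCc2ccccc2)c(OCc2ccccc2)c1 | intermediate
13 | (4R,5S)-4-(hydroxymethyl)-2-oxo-5-[3,4,5-tris(benzyloxy)phenyl]oxolane-3-carbaldehyde (C3 epimerisable) | O=CC1C(=O)O[C@H](c2cc(OCc3ccccc3)c(OCc3ccccc3)c(OCc3ccccc3)c2)[C@H]1CO | intermediate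
14 | (3S,3aR,6aS)-6-hydroxy-3-[3,4,5-tris(benzyloxy)phenyl]tetrahydro-1H,3H-furo[3,4-c]furan-1-one (both C6 epimers) | O=C1O[C@H](c3cc(OCc4ccccc4)c(OCc4ccccc4)c(OCc4ccccc4)c3)[C@H]2COC(O)[C@@H]12 | intermediate
15 | 1,2-bis(benzyloxy)benzene | c1ccc(OCc2ccccc2)c(OCc2ccccc2)c1 | starting material
16 | (3S,3aR,6S,6aS)-6-[3,4-bis(benzyloxy)phenyl]-3-[3,4,5-tris(benzyloxy)phenyl]tetrahydro-1H,3H-furo[3,4-c]furan-1-one | O=C1O[C@H](c3cc(OCc4ccccc4)c(OCc4ccccc4)c(OCc4ccccc4)c3)[C@H]2CO[C@H](c3ccc(OCc4ccccc4)c(OCc4ccccc4)c3)[C@@H]12 | intermediate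
17 | (3S,3aR,6S,6aS)-6-(3,4-dihydroxyphenyl)-3-(3,4,5-trihydroxyphenyl)tetrahydro-1H,3H-furo[3,4-c]furan-1-one (CNP0290035.1) | O=C1O[C@H](c2cc(O)c(O)c(O)c2)[C@H]2CO[C@H](c3ccc(O)c(O)c3)[C@@H]12 | target

**Step count and risks**

Total step count: 9. Longest linear sequence: 9 steps (1 to 17).

Steps most likely to fail:

Step 7 (Proposed new method). The magnesium enolate may close on oxygen instead of taking up CO2 (Cloke–Wilson-type rearrangement to a dihydrofuran). The benzylic iodide may lose HI, or carboxylation may not compete with re-closure to the cyclopropane. The fallback uses known chemistry, sets out from lactone 8 and returns at lactol 14. The carboxyl carbon is first attached to the cyclopropane carbon C1 by enolate acylation (LiN(iPr)2, THF, −78 °C, then Boc2O), which should give tert-butyl (1R,5R,6S)-2-oxo-6-[3,4,5-tris(benzyloxy)phenyl]-3-oxabicyclo[3.1.0]hexane-1-carboxylate F1. iBu2AlH at −78 °C should then reduce the lactone carbonyl in preference to the hindered tert-butyl ester and give tert-butyl (1R,5R,6S)-2-hydroxy-6-[3,4,5-tris(benzyloxy)phenyl]-3-oxabicyclo[3.1.0]hexane-1-carboxylate F2. CF3CO2H in CH2Cl2 at 0 °C should trigger the acid-mediated ring expansion of this doubly activated donor–acceptor cyclopropane: the ester carbonyl oxygen captures the benzylic cation at the future C3 from the side that gives the trans lactone, 2-methylpropene is lost, and tautomerisation with lactol closure gives 14.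

Step 8. The oxocarbenium ion may lose the C6a proton to give the conjugated enol ether. The new benzylic ether may ionise and take up a second arene (diarylmethane formation), the benzylic lactone C3–O2 bond may ionise, or the trioxygenated ring of a second molecule may compete as the nucleophile. The fallback sets out from 14 and returns at 16. Acetylation (Ac2O, pyridine) should give (3S,3aR,6aS)-6-acetoxy-3-[3,4,5-tris(benzyloxy)phenyl]tetrahydro-1H,3H-furo[3,4-c]furan-1-one F3. F3 is then coupled at −40 °C under BF3·OEt2 with 1.2 equivalents of potassium [3,4-bis(benzyloxy)phenyl]trifluoroborate F4, made from the commercial boronic acid with KHF2. This is the known addition of an organotrifluoroborate to an oxocarbenium ion; it is ipso-selective, needs no excess arene, and should again deliver the aryl group to the convex face.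

Step 9. Hydrogenolysis may go on to cleave the benzylic C3–O2 and C6–O5 bonds, or stop before all five benzyl groups are removed. The fallback sets out from 16 and returns at 17 directly: non-reductive debenzylation with BCl3 and pentamethylbenzene as cation scavenger in CH2Cl2 at −78 °C. This fallback makes no new compound (F0).

**Further compounds**

F1 | step 7 | tert-butyl (1R,5R,6S)-2-oxo-6-[3,4,5-tris(benzyloxy)phenyl]-3-oxabicyclo[3.1.0]hexane-1-carboxylate | O=C1OC[C@@H]2[C@@H](c3cc(OCc4ccccc4)c(OCc4ccccc4)c(OCc4ccccc4)c3)[C@]12C(=O)OC(C)(C)C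
F2 | step 7 | tert-butyl (1R,5R,6S)-2-hydroxy-6-[3,4,5-tris(benzyloxy)phenyl]-3-oxabicyclo[3.1.0]hexane-1-carboxylate (both C2 epimers) | OC1OC[C@@H]2[C@@H](c3cc(OCc4ccccc4)c(OCc4ccccc4)c(OCc4ccccc4)c3)[C@]12C(=O)OC(C)(C)C
F3 | step 8 | (3S,3aR,6aS)-6-acetoxy-3-[3,4,5-tris(benzyloxy)phenyl]tetrahydro-1H,3H-furo[3,4-c]furan-1-one (both C6 epimers) | O=C1O[C@H](c3cc(OCc4ccccc4)c(OCc4ccccc4)c(OCc4ccccc4)c3)[C@H]2COC(OC(C)=O)[C@@H]12
F4 | step 8 | potassium [3,4-bis(benzyloxy)phenyl]trifluoroborate | [K+].F[B-](F)(F)c1ccc(OCc2ccccc2)c(OCc2ccccc2)c1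
F0 | step 9 | none | none
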